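**Retrosynthetic overview**

- The two esters come off in reverse order of installation: first the isovalerate on the homopropargylic oxygen, then the senecioate on the thenyl oxygen. A silyl ether on the butynol oxygen keeps the two hydroxyls apart until then.
- Structural feature: ring A (the thiophene bearing the CH2O group) has only hydrogen on C3 and C4. Its C2–C3–C4–C5 chain is therefore a masked buta-1,3-diyne running from the CH2O carbon to C2 of ring B, while the C≡C–CH2CH2O unit on ring B is the only other alkyne and is not conjugated to a second triple bond.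
- Key disconnection: both C–S bonds of ring A, leading back to a HOCH2–C≡C–C≡C–(ring B) diynol and sulfide, with no aryl–aryl cross-coupling.
- The diynol is cut at its central sp–sp bond (Cadiot–Chodkiewicz) into 3-bromoprop-2-yn-1-ol and a 2-ethynylthiophene. The ethynyl group comes from an aldehyde by one-carbon homologation, and the silyloxybutynyl chain by Sonogashira coupling.
- Ring order: ring B is bought as 5-bromothiophene-2-carbaldehyde; ring A is built onto it de novo in step 6.

Key step: step 6

**Route**

Step 1
Reactants: 1 but-3-yn-1-ol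
Product: 2 tert-butyl(but-3-yn-1-yloxy)diphenylsilane
Conditions: TBDPSCl, imidazole, CH2Cl2, 0 °C to rt
Reagents that add atoms: tert-butyldiphenylsilyl chloride (TBDPSCl), CC(C)(C)[Si](Cl)(c1ccccc1)c1ccccc1
Why: Imidazole-mediated silylation of a primary alcohol should be clean, and the bulky silyl ether is chosen because it should withstand carbonate in methanol, aqueous butylamine and aqueous sulfide later on, which an ester would not.

Step 2
Reactants: 2 tert-butyl(but-3-yn-1-yloxy)diphenylsilane; 3 5-bromothiophene-2-carbaldehyde
Product: 4 5-[4-(tert-butyldiphenylsilyloxy)but-1-yn-1-yl]thiophene-2-carbaldehyde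
Conditions: Pd(PPh3)2Cl2 (cat.), CuI (cat.), Et3N, THF, rt to 40 °C, argon
Reagents that add atoms: none
Why: Sonogashira coupling; the formyl group makes the C–Br bond electron-poor, so oxidative addition to zerovalent palladium should be fast, and the aldehyde and silyl ether are spectators.

Step 3
Reactants: 4 5-[4-(tert-butyldiphenylsilyloxy)but-1-yn-1-yl]thiophene-2-carbaldehyde; 5 dimethyl (1-diazo-2-oxopropyl)phosphonate
Product: 7 2-ethynyl-5-[4-(tert-butyldiphenylsilyloxy)but-1-yn-1-yl]thiophene, via diazoalkene 6 (not isolated)
Conditions: K2CO3, MeOH, 0 °C to rt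
Reagents that add atoms: none
Why: Seyferth–Gilbert homologation in its Ohira–Bestmann form: methanolysis of 5 releases dimethyl (diazomethyl)phosphonate, whose anion condenses with the non-enolisable aldehyde in Horner–Wadsworth–Emmons fashion to diazoalkene 6, which loses N2 and undergoes a 1,2-hydrogen shift to the terminal alkyne under conditions the silyl ether tolerates.

Step 4
Reactants: 8 prop-2-yn-1-ol (propargyl alcohol)
Product: 9 3-bromoprop-2-yn-1-ol
Conditions: NBS, AgNO3 (cat.), acetone, rt, dark; used fresh
Reagents that add atoms: N-bromosuccinimide (NBS), O=C1CCC(=O)N1Br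
Why: AgNO3-catalysed electrophilic bromination of a terminal alkyne C–H by NBS is a standard entry to 1-bromoalkynes and leaves the primary alcohol untouched.

Step 5
Reactants: 7 2-ethynyl-5-[4-(tert-butyldiphenylsilyloxy)but-1-yn-1-yl]thiophene; 9 3-bromoprop-2-yn-1-ol
Product: 10 5-{5-[4-(tert-butyldiphenylsilyloxy)but-1-yn-1-yl]thiophen-2-yl}penta-2,4-diyn-1-ol
Conditions: CuCl (cat.), NH2OH·HCl, 30% aq. n-BuNH2, THF/MeOH, 0 °C to rt, slow addition of 9; product carried on at once
Reagents that add atoms: none
Why: Cadiot–Chodkiewicz coupling: only the terminal alkyne of 7 is cuprated and should couple with the bromoalkyne to the unsymmetrical diyne, with hydroxylamine holding copper in the monovalent state so that oxidative homocoupling is suppressed, and the internal alkyne and silyl ether take no part.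

Step 6
Reactants: 10 5-{5-[4-(tert-butyldiphenylsilyloxy)but-1-yn-1-yl]thiophen-2-yl}penta-2,4-diyn-1-ol
Product: 12 {5'-[4-(tert-butyldiphenylsilyloxy)but-1-yn-1-yl]-2,2'-bithiophen-5-yl}methanol, via enynethiol 11 (not isolated)
Conditions: Na2S·9H2O (2 equiv), degassed DMF, rt to 40 °C, argon; then aq. NH4Cl
Reagents that add atoms: sodium sulfide nonahydrate (Na2S·9H2O), [Na+].[Na+].[S-2].O.O.O.O.O.O.O.O.O
Why: Hydrosulfide from Na2S·9H2O should add anti, in conjugate fashion, to the CH2OH-bearing terminus of the electron-poor buta-1,3-diyne to give the (Z)-enynethiol 11 as its thiolate, whose sulfur then attacks the far alkyne carbon next to ring B; protonation of the resulting vinyl anion leaves the aromatic thiophene. The closest known reaction type is the sulfide annulation of 1,3-diynes, diaryl diynes and diynols alike, to 2,5-disubstituted thiophenes, which mirrors the biogenesis of natural bithiophenes from polyynes. Ring A is closed in a 5-endo-dig mode, with the two C–S bonds made to the outer carbons of the diyne, so the 2,2'-bithiophene appears with its hydroxymethyl group already in place. No stereocenter is created. The step needs chemoselectivity for the diyne over the isolated thienyl alkyl alkyne: the diyne has the lower LUMO and offers a second triple bond within reach of the thiolate, the monoyne has neither, and the small excess of sulfide and mild temperature should keep background hydrothiolation slow. The silyl ether and the primary alcohol should tolerate aqueous sulfide, so the two oxygens stay differentiated.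

Step 7
Reactants: 12 {5'-[4-(tert-butyldiphenylsilyloxy)but-1-yn-1-yl]-2,2'-bithiophen-5-yl}methanol; 13 3-methylbut-2-enoic acid (senecioic acid)
Product: 14 {5'-[4-(tert-butyldiphenylsilyloxy)but-1-yn-1-yl]-2,2'-bithiophen-5-yl}methyl 3-methylbut-2-enoate
Conditions: EDC·HCl, DMAP (cat.), CH2Cl2, 0 °C to rt
Reagents that add atoms: none
Why: Carbodiimide (Steglich-type) esterification of a primary thenyl alcohol with N-(3-dimethylaminopropyl)-N'-ethylcarbodiimide hydrochloride; with only catalytic 4-(dimethylamino)pyridine at low temperature and no trialkylamine, the activated senecioyl group should not be deprotonated at a γ-methyl, so the double bond stays conjugated.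

Step 8
Reactants: 14 {5'-[4-(tert-butyldiphenylsilyloxy)but-1-yn-1-yl]-2,2'-bithiophen-5-yl}methyl 3-methylbut-2-enoate
Product: 15 [5'-(4-hydroxybut-1-yn-1-yl)-2,2'-bithiophen-5-yl]methyl 3-methylbut-2-enoate
Conditions: TBAF, AcOH, THF, 0 °C to rt
Reagents that add atoms: none
Why: Fluoride-induced desilylation with tetrabutylammonium fluoride is driven by the strong Si–F bond, and buffering with acetic acid keeps the medium near neutral so that the thenyl ester should be neither cleaved nor deconjugated.

Step 9
Reactants: 15 [5'-(4-hydroxybut-1-yn-1-yl)-2,2'-bithiophen-5-yl]methyl 3-methylbut-2-enoate; 16 3-methylbutanoyl chloride (isovaleryl chloride)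
Product: 17 {5'-[4-(3-methylbutanoyloxy)but-1-yn-1-yl]-2,2'-bithiophen-5-yl}methyl 3-methylbut-2-enoate (target CNP0114739.0)
Conditions: pyridine, DMAP (cat.), CH2Cl2, 0 °C
Reagents that add atoms: none
Why: Acylation of a primary alcohol by an acyl chloride under nucleophilic catalysis, with pyridine as HCl scavenger; the senecioate already present is not an activated acyl group and should be unaffected, and the target has no stereocenter or E/Z element to control.

**Compound list**

1 | but-3-yn-1-ol | C#CCCO | starting material
2 | tert-butyl(but-3-yn-1-yloxy)diphenylsilane | C#CCCO[Si](c1ccccc1)(c1ccccc1)C(C)(C)C | intermediate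
3 | 5-bromothiophene-2-carbaldehyde (ring B) | O=Cc1ccc(Br)s1 | starting material
4 | 5-[4-(tert-butyldiphenylsilyloxy)but-1-yn-1-yl]thiophene-2-carbaldehyde | O=Cc1ccc(C#CCCO[Si](c2ccccc2)(c2ccccc2)C(C)(C)C)s1 | intermediate
5 | dimethyl (1-diazo-2-oxopropyl)phosphonate (Ohira–Bestmann reagent) | CC(=O)C(=[N+]=[N-])P(=O)(OC)OC | starting material
6 | 2-(2-diazoethenyl)-5-[4-(tert-butyldiphenylsilyloxy)but-1-yn-1-yl]thiophene (diazoalkene, not isolated) | [N-]=[N+]=C=Cc1ccc(C#CCCO[Si](c2ccccc2)(c2ccccc2)C(C)(C)C)s1 | intermediate
7 | 2-ethynyl-5-[4-(tert-butyldiphenylsilyloxy)but-1-yn-1-yl]thiophene | C#Cc1ccc(C#CCCO[Si](c2ccccc2)(c2ccccc2)C(C)(C)C)s1 | intermediate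
8 | prop-2-yn-1-ol (propargyl alcohol) | C#CCO | starting material
9 | 3-bromoprop-2-yn-1-ol | OCC#CBr | intermediate
10 | 5-{5-[4-(tert-butyldiphenylsilyloxy)but-1-yn-1-yl]thiophen-2-yl}penta-2,4-diyn-1-ol | OCC#CC#Cc1ccc(C#CCCO[Si](c2ccccc2)(c2ccccc2)C(C)(C)C)s1 | intermediate
11 | (Z)-2-sulfanyl-5-{5-[4-(tert-butyldiphenylsilyloxy)but-1-yn-1-yl]thiophen-2-yl}pent-2-en-4-yn-1-ol (enynethiol, present as its sodium thiolate, not isolated) | OC/C(S)=C/C#Cc1ccc(C#CCCO[Si](c2ccccc2)(c2ccccc2)C(C)(C)C)s1 | intermediate
12 | {5'-[4-(tert-butyldiphenylsilyloxy)but-1-yn-1-yl]-2,2'-bithiophen-5-yl}methanol | OCc1ccc(-c2ccc(C#CCCO[Si](c3ccccc3)(c3ccccc3)C(C)(C)C)s2)s1 | intermediate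
13 | 3-methylbut-2-enoic acid (senecioic acid) | CC(C)=CC(=O)O | starting material
14 | {5'-[4-(tert-butyldiphenylsilyloxy)but-1-yn-1-yl]-2,2'-bithiophen-5-yl}methyl 3-methylbut-2-enoate | CC(C)=CC(=O)OCc1ccc(-c2ccc(C#CCCO[Si](c3ccccc3)(c3ccccc3)C(C)(C)C)s2)s1 | intermediate
15 | [5'-(4-hydroxybut-1-yn-1-yl)-2,2'-bithiophen-5-yl]methyl 3-methylbut-2-enoate | CC(C)=CC(=O)OCc1ccc(-c2ccc(C#CCCO)s2)s1 | intermediate
16 | 3-methylbutanoyl chloride (isovaleryl chloride) | CC(C)CC(=O)Cl | starting material
17 | {5'-[4-(3-methylbutanoyloxy)but-1-yn-1-yl]-2,2'-bithiophen-5-yl}methyl 3-methylbut-2-enoate (CNP0114739.0) | CC(C)=CC(=O)OCc1ccc(-c2ccc(C#CCCOC(=O)CC(C)C)s2)s1 | target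

**Step count and risks**

Total step count: 9.
Longest linear sequence: 8 steps (steps 1, 2, 3, 5, 6, 7, 8 and 9, from but-3-yn-1-ol 1); step 4 is a one-step side branch.

Steps most likely to fail:

1. Step 6 (sulfide annulation). The sulfide, or the hydroxide it generates, may react beyond the diyne: hydrothiolation of the isolated alkyne, base-induced β-elimination of the silyloxy group across the propargylic CH2CH2O unit, or slow loss of the silyl group. The diynol may also oligomerise before it cyclises. Fallback: keep the same ring construction but carry it out before the monoyne and the silyl ether exist. Setting out from 3, Seyferth–Gilbert homologation with 5 (K2CO3, MeOH) would give 2-bromo-5-ethynylthiophene F1. Cadiot–Chodkiewicz coupling of F1 with 9 would give 5-(5-bromothiophen-2-yl)penta-2,4-diyn-1-ol F2. Na2S·9H2O in DMF would close ring A to (5'-bromo-2,2'-bithiophen-5-yl)methanol F3. Sonogashira coupling of F3 with 2 (Pd(PPh3)2Cl2, CuI, Et3N, THF, 50 °C) would then rejoin the route at 12.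

2. Step 5 (Cadiot–Chodkiewicz coupling). Homocoupling and decomposition of the bromopropargyl alcohol may outrun the cross-coupling, and the diynol may polymerise on concentration. Fallback: reverse the roles of the two partners so that the labile bromoalkyne is not needed. Setting out from 7, bromination (NBS, catalytic AgNO3, acetone) would give 2-(bromoethynyl)-5-[4-(tert-butyldiphenylsilyloxy)but-1-yn-1-yl]thiophene F4. Coupling of F4 with an excess of inexpensive propargyl alcohol 8 (CuCl, NH2OH·HCl, aqueous n-BuNH2) would return to the route at 10.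

3. Step 7 (senecioate esterification). Activation of the acid may allow γ-deprotonation and drift of the double bond out of conjugation to the 3-methylbut-3-enoate, or rearrangement of the activated acid may stall the coupling. Fallback: activate the alcohol instead of the acid. Setting out from 12, Mitsunobu esterification with 13 (PPh3, diisopropyl azodicarboxylate, THF, 0 °C) would use the carboxylate only as a nucleophile, never activating its acyl group, and would arrive directly at 14 with no new compound on the way.

**Further compounds**

F1 | step 6 | 2-bromo-5-ethynylthiophene | C#Cc1ccc(Br)s1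
F2 | step 6 | 5-(5-bromothiophen-2-yl)penta-2,4-diyn-1-ol | OCC#CC#Cc1ccc(Br)s1
F3 | step 6 | (5'-bromo-2,2'-bithiophen-5-yl)methanol | OCc1ccc(-c2ccc(Br)s2)s1
F4 | step 5 | 2-(bromoethynyl)-5-[4-(tert-butyldiphenylsilyloxy)but-1-yn-1-yl]thiophene | BrC#Cc1ccc(C#CCCO[Si](c2ccccc2)(c2ccccc2)C(C)(C)C)s1
F0 | step 7 | none | none
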